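(The data are calculated from invented constants; the scatter is artificial.)

What can you still gain from this flask once it has reached 30 min? The flask, the earlier runs and the options are these:

| setting | eta | gamma | flask |
|---|---|---|---|
| substrate | 0.020 M | 0.030 M | 0.020 M |
| coupling partner | 0.012 M | 0.012 M | 0.0120 M |
| free catalyst | 1 mM | 1 mM | 1.0 mM |
| temperature | 100 °C | 85 °C | 100 °C |
| remark | the very flask that is asked about, followed so far | run made earlier |  |
| time |  |  | 30 min |

| run | time / min | target / % | substrate / % |
|---|---|---|---|
| eta | 2.50 | 17 | 12 |
| eta | 4.00 | 23 | 5 |
| eta | 6.00 | 28 | 0 |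
| eta | 10.0 | 31 | 0 |
| eta | 20.0 | 32 | 0 |
| eta | 30.0 | 30 | 0 |
| gamma | 2.00 | 0 | 37 |
| gamma | 5.00 | 6 | 16 |
| gamma | 8.00 | 12 | 9 |
| gamma | 12.0 | 18 | 3 |
| gamma | 20.0 | 22 | 0 |
| gamma | 25.0 | 22 | 0 |

(scatter of a reading: 1.5 percentage points)

- ash: change nothing and wait 1.0 h more
- birch: at 30 min add free catalyst, 100 % of the amount charged, then wait 1.0 h
- maple: at 30 min add coupling partner, 50.0 % of the amount charged, then wait 1.0 h
- larch: at 30 min raise the temperature by 20 K, then wait 1.0 h
- oak: at 30 min take out 90 % of the target then present, then wait 1.0 h

- target that was removed still counts
- additions bring no volume worth counting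

- target, in percent of the substrate first charged, at 30 min
- which option adds most target ("none" when 2 percentage points or less is all one gets) (ash / birch / maple / larch / oak / none)
- target present, with what was taken out counted in, in percent of the substrate first charged, after maple
- target present, with what was taken out counted in, in percent of the substrate first charged, after oak

1. Read the plateau of the eta run, the flask itself, as a concentration of target. Its last 3 readings average to 6.20 mM, which is 31.0 % of the substrate charged.

2. Now take a second way, through the gamma run, which had more substrate and a lower temperature. Its plateau is 6.60 mM. Put over this flask's charge, that gives 33.0 %. The two ways part by 2 percentage points, close to the reading scatter of 1.5 points. I therefore keep their mean, the plateau amount M, 6.40 mM, and commit to 32.0 % for now.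

3. But both runs charged the same coupling partner, so this agreement could be cheating: partner might be what ends them. Look at when target stops. In each run it stops rising at or soon after the first zero substrate reading, which comes at 6.00 min in eta and, later, at 20.0 min in gamma. So I take substrate as what ended them.

4. Where did the substrate go? In gamma, 18.9 mM had left by 2.00 min with target at 0 %, more than the catalyst charge of 1 mM can hold. So a second route is racing the catalyst.

5. Use the symmetric case as the zero of the scale: the substrate level at which both routes run equally fast. My assumption is that the catalyst turns over at a steady rate proportional to its charge, while the loss goes as the square of c_substrate. Above that level the loss wins, below it the catalyst wins. M then follows that level rather than the charge, and it scales as the square root of the catalyst.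

6. In this flask, c_substrate reads 0 % at 30.0 min, so I expect no option to add anything: none is my best, and maple and oak both stay at 32.0 %.

The forecast gave 31 % for now, maple as best, 46 % after maple and 31 % after oak, saying of the stop at the lower temperature: “That looks like reagent exhaustion, not catalyst decay”.

The simulation gives 31.6 % now, none as best, 31.6 % after maple and 31.6 % after oak.

    catalyst intermediate D → free catalyst + target (k = 0.0590 s⁻¹, Ea = 102 kJ mol⁻¹)
    catalyst intermediate C ⇌ released group + catalyst intermediate D (K = 0.0240 M, k = 3.90 s⁻¹, Ea = 93.0 kJ mol⁻¹, ΔH = −43.0 kJ mol⁻¹)
    catalyst intermediate A → catalyst intermediate B (k = 2.00 s⁻¹, Ea = 81.0 kJ mol⁻¹)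
    2 substrate → self-condensation product (k = 0.660 M⁻¹ s⁻¹, Ea = 78.0 kJ mol⁻¹)
    released group → by-product carried off (k = 1.70 × 10⁻⁴ s⁻¹, Ea = 125 kJ mol⁻¹)
    free catalyst → spent catalyst (k = 4.50 × 10⁻⁷ s⁻¹, Ea = 124 kJ mol⁻¹)
    substrate + free catalyst → catalyst intermediate A (k = 100 M⁻¹ s⁻¹, Ea = 64.0 kJ mol⁻¹)
    coupling partner + catalyst intermediate B ⇌ catalyst intermediate C (K = 120 M⁻¹, k = 4.40 M⁻¹ s⁻¹, Ea = 53.0 kJ mol⁻¹, ΔH = −5.00 kJ mol⁻¹)
    (constants at 100 °C)

M, 6.40 mM, stands against 6.31 mM of target in this flask. At 30.0 min this flask holds 0 % of its substrate and 47.4 % of its coupling partner still free, so substrate is the limiting reagent. Taking self-condensation away lifts this flask from 31.6 % to 59.7 %, the largest single effect. For the neighbour flask with 0.0040 M of free catalyst, the square root of the catalyst ratio carries M to 64.0 % of the substrate, more than the 60.0 % that its coupling partner charge equals; that flask stands at 59.0 %, with 1.6 % of its coupling partner left.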